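Readings and results come from a simulation with constants of no real substance; the scatter is artificial.

**The pitfall.** The trap was to read the dawn share off the winter run, which had made 0.0460 M of product by 8.4 h, more than the 0.0254 M of the spring run, and had drawn its partner down by that amount.

common to all: partner 0.100 M
- winter: starting material 0.100 M; free catalyst 0.0100 M
- dusk: starting material 0.100 M; free catalyst 0.0150 M
- spring: starting material 0.0500 M; free catalyst 0.0100 M
- dawn: starting material 0.0150 M; free catalyst 0.0100 M; time 8.4 h

| run | time / h | [product] / M |
|---|---|---|
| winter run | 1.2 | 0.0114 |
| winter run | 2.4 | 0.0210 |
| winter run | 3.6 | 0.0282 |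
| winter run | 4.8 | 0.0339 |
| winter run | 6.0 | 0.0388 |
| winter run | 7.2 | 0.0431 |
| winter run | 8.4 | 0.0460 |
| dusk run | 1.2 | 0.0163 |
| dusk run | 2.4 | 0.0288 |
| dusk run | 3.6 | 0.0379 |
| dusk run | 4.8 | 0.0443 |
| dusk run | 6.0 | 0.0498 |
| dusk run | 7.2 | 0.0545 |
| dusk run | 8.4 | 0.0574 |
| spring run | 1.2 | 0.0060 |
| spring run | 2.4 | 0.0104 |
| spring run | 3.6 | 0.0146 |
| spring run | 4.8 | 0.0180 |
| spring run | 6.0 | 0.0204 |
| spring run | 7.2 | 0.0224 |
| spring run | 8.4 | 0.0254 |

(standard deviation of a reading: 3 × 10⁻⁴ M)

* order of the initial rate in [starting material], near the charge of the winter run, the rate being that where two percent of its starting material are product (one fixed amount of product, the same in the runs compared)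
* order of the initial rate in [free catalyst], near the charge of the winter run, the rate being that where two percent of its starting material are product
* product in the dawn run at 8.4 h, as a share of the starting material charged

- Overall: starting material + partner -> product, with free catalyst as catalyst.
- Constant volume, constant temperature.
- The analysis sees a species whether free or bound.
- An order is taken over about fifteen percent of the charge, up and down.

**First link.** At the first reading, spring over winter was 0.526 for a charge ratio of 0.500, and dusk over winter 1.43 for a catalyst ratio of 1.50. So I took both orders as close to one. With partner at 6.67 times the starting material in the dawn run (pseudo-first-order), I expected the share turned in a given time to depend little on that charge.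

**Second link.** The spring reading at 8.4 h is 50.8% of its charge, with a scatter of 0.600% of that charge. That gives 0.709, the clearing number, the natural log of starting material charged over starting material remaining.

**Third link.** Winter's clearing number was 0.616, lower than spring's. I took mean partner as the charge less half the final product: 0.0770 M in winter, 0.0873 M in spring. The clearing ratio 1.15 nearly matches the partner ratio 1.13. Dawn's partner should average 0.0963 M, the charge less a quarter of its starting material. Scaling in proportion gives 0.782, or 54.3%.

**Weak link.** No run varied the partner's charge, so I tested that proportion inside the spring run. From 3.6 h onward, clearing per hour fell by a factor of 0.791, while mean partner fell by a factor of 0.863, a smaller change. So I read some of the slowing in the spring run as not the partner's, and gave the partner part of the credit. Midway between spring's number and the scaled one stands 0.746, and I committed to 52.6%.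

**The forecast.** It gave orders of 1.05 and 1.05 and a dawn share of 54%, above mine, and remarked that the “slow drift suggests mild product inhibition or catalyst loss”.

**The result.** The dawn run gave 50.8%, 3.2 percentage points below the forecast's share, and the orders came out at 1.0 and 0.99.

    free catalyst + partner ⇌ catalyst-reagent complex, settled at all times (11.30 /M)
    catalyst-reagent complex + starting material → product + free catalyst (21.20 /M/h)
    free catalyst + partner → spent catalyst + partner (1.339 /M/h)

**Clearing again.** The apparent order in [partner] early in the winter run was 0.51. Dawn's clearing number was 0.710, which over 8.4 h is 0.0846 /h. The spring run came to half its charge at 8.67 h, which is 0.0800 /h, slightly slower than the dawn run.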